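Open a ledger on free monomer, the limiting reagent, and give each mole charged one of 3 entries: still free, in chains, or turned into isomer of the product.

| flask | free monomer | pre-initiator | remark | time |
|---|---|---|---|---|
| green | 0.0090 M | 3.1 mol% | run made earlier |  |
| blue | 0.081 M | 3.1 mol% | run made earlier |  |
| Saturday's | 0.0060 M | 3.1 mol% |  | 2.5 h |
| Friday's | 0.020 M | 3.1 mol% |  | 2.5 h |
| Tuesday's | 0.060 M | 3.1 mol% |  | 2.5 h |

| run | time / min | monomer in chains / % | isomer of the product / % |
|---|---|---|---|
| green | 8.00 | 1.9 | 0.6 |
| green | 15.0 | 2.2 | 0 |
| green | 30.0 | 5.7 | 1.4 |
| green | 60.0 | 13.5 | 2.5 |
| green | 120 | 26.1 | 3.6 |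
| blue | 20.0 | 11.2 | 1.5 |
| blue | 40.0 | 24.7 | 3.4 |
| blue | 60.0 | 37.1 | 6.5 |
| blue | 80.0 | 45.5 | 7.1 |
| blue | 120 | 56.8 | 13.5 |

(each reading ± 1 percentage point)

- the numbers in the tables scatter by 1 percentage point (one standard deviation)
- reactions considered so far: free monomer + initiator -> living end + monomer in chains; free monomer + living end -> monomer in chains + living end; 2 living end <-> resting dimer; pre-initiator <-> initiator; monomer in chains <-> isomer of the product
- "hardly changes" means that all values lie within two and a half points (for a concentration: within two and a half percent of the largest)

- share of monomer in chains in all that became monomer in chains or isomer of the product for Saturday's, Friday's, Tuesday's, in this order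
- how that number moves from the first to the last of them (rises all the way / hardly changes / falls, then rises / rises, then falls / falls all the way)

The last line of the blue run shows how the books work. Of the free monomer charged, 56.8% stands in chains and 13.5% as isomer of the product, so by subtraction 29.7% remains free. The share asked for ignores the free entry, so I treat the isomer as a small correction to the chains and reckon that correction alone.

The earliest isomer entries are close to the scatter in size, so I sum the entries over all lines of both runs. Isomer then stands to chains as 0.178. I call this reading the isomer ratio, the moles of isomer of the product per mole of monomer in chains. The share in chains is one over one plus that ratio, which gives 84.9%.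

The last lines taken singly give ratios of 0.138 for green and 0.238 for blue, and these carry the scatter. Even so, they put the share between 87.9% and 80.8%. I commit to 84.9% for each of the new flasks.

The forecast gives 85%, 85% and 85%, with the shape hardly changes, holding that the isomer behaves like “a rapidly equilibrated or parallel product, independent of concentration”. My figure comes from the same readings, so the two meeting tests nothing.

Saturday's, Friday's and Tuesday's give 84.0%, 83.3% and 82.5%, so the share hardly changes, and the forecast held.

    free monomer + initiator → living end + monomer in chains (k = 0.360 M⁻¹ s⁻¹)
    free monomer + living end → monomer in chains + living end, rate k2*[living end]*[free monomer] (k = 1.30 M⁻¹ s⁻¹)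
    2 living end ⇌ resting dimer, settled at all times (K = 65000 M⁻¹)
    pre-initiator ⇌ initiator (K = 0.410, k = 8.50 × 10⁻⁴ s⁻¹)
    monomer in chains ⇌ isomer of the product (K = 0.290, k = 8.50 × 10⁻⁵ s⁻¹)

Against the carried isomer ratio of 0.178, Saturday's flask stands at 0.190, from 4.67% isomer on 24.6% chains, and Tuesday's at 0.212, from 12.5% on 59.1%. One reason Saturday's isomer entry stays this small at the asked time is that isomer of the product falls back to monomer in chains. In Saturday's flask, the relaxation half-life of that pair by that step alone, 0.509 h, is shorter than the 2.5 h of the run. Without the falling back, Saturday's share goes from 84.0% to 70.7%.

The readings were computed on assumed constants; scatter was added.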